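The lactone ring (O1, C2, C3, C4, C5) is opened between O1 and C2. C3 carries two carbon substituents, C2 and the benzylic carbon of the guaiacylmethyl group, and both can be carried as ester groups of a hydroxymalonate. The key step lets the C5 hydroxyl close onto one of these two diastereotopic esters, which forms the ring and fixes C3 relative to C4 in one operation. The precursor is a diallyl 2-hydroxymalonate whose central carbon bears an (S)-configured chain with a primary hydroxyl and the protected syringylmethyl group, made by a D-proline aldol on a ketomalonate. The surviving ester is then turned into the guaiacylmethyl group.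

Key step: step 7

Remark on the chemistry: the malonate esters are taken as allyl esters, because the ester that survives the ring closure must later be removed without hydrolysing the lactone; hydrolysis would open the ring to a hydroxymalonate with two equivalent carboxyl groups and so erase the C3 centre that the key step sets.

Step 1
Reactants: 1 sinapic acid [(E)-3-(4-hydroxy-3,5-dimethoxyphenyl)prop-2-enoic acid]
Product: 2 3-(4-hydroxy-3,5-dimethoxyphenyl)propanoic acid
Conditions: H2 (1 atm), 10% Pd/C, MeOH, rt
Reagents that add atoms: none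
Why: Heterogeneous catalytic hydrogenation saturates the cinnamic C=C bond while the arene, the acid and the methoxy groups are inert, and no stereocentre is formed.

Step 2
Reactants: 2 3-(4-hydroxy-3,5-dimethoxyphenyl)propanoic acid
Product: 3 benzyl 3-[4-(benzyloxy)-3,5-dimethoxyphenyl]propanoate
Conditions: BnBr (2.4 equiv), K2CO3, DMF, 60 °C
Reagents that add atoms: benzyl bromide, BrCc1ccccc1
Why: Williamson-type O-alkylation, in which K2CO3 deprotonates both the phenol and the acid and each anion displaces bromide from benzyl bromide, so that the ether and the ester are installed in one operation.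

Step 3
Reactants: 3 benzyl 3-[4-(benzyloxy)-3,5-dimethoxyphenyl]propanoate
Product: 4 3-[4-(benzyloxy)-3,5-dimethoxyphenyl]propanal
Conditions: i-Bu2AlH (1.1 equiv), CH2Cl2, −78 °C; MeOH, then aq. potassium sodium tartrate
Reagents that add atoms: none
Why: Partial ester reduction with i-Bu2AlH, in which the tetrahedral aluminium hemiacetal is stable at −78 °C and releases the aldehyde only on work-up, the aryl benzyl ether being untouched.

Step 4
Reactants: 5 tartronic acid (2-hydroxypropanedioic acid)
Product: 6 bis(prop-2-en-1-yl) 2-hydroxypropanedioate (diallyl tartronate)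
Conditions: allyl alcohol (6 equiv), TsOH·H2O (cat.), toluene, reflux, Dean–Stark trap
Reagents that add atoms: allyl alcohol (prop-2-en-1-ol), C=CCO
Why: Fischer esterification driven by azeotropic removal of water, the secondary hydroxyl being too poor a nucleophile to compete with the excess allyl alcohol.

Step 5
Reactants: 6 bis(prop-2-en-1-yl) 2-hydroxypropanedioate
Product: 7 bis(prop-2-en-1-yl) 2-oxopropanedioate (diallyl ketomalonate)
Conditions: Dess–Martin periodinane (1.2 equiv), CH2Cl2, rt; filtration, distillation
Reagents that add atoms: none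
Why: Dess–Martin oxidation of a secondary alcohol to the ketone, worked up without water because the tricarbonyl product hydrates readily, the allyl C=C bonds being inert to the periodinane.

Step 6
Reactants: 4 3-[4-(benzyloxy)-3,5-dimethoxyphenyl]propanal, 7 bis(prop-2-en-1-yl) 2-oxopropanedioate
Product: 9 bis(prop-2-en-1-yl) 2-hydroxy-2-[(2S)-1-[4-(benzyloxy)-3,5-dimethoxyphenyl]-3-hydroxypropan-2-yl]propanedioate, via aldol aldehyde 8 (not isolated)
Conditions: D-proline [(R)-pyrrolidine-2-carboxylic acid] (30 mol%), CH2Cl2, rt; then NaBH4, EtOH, −20 °C; AcOH quench, rapid extractive work-up, used crude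
Reagents that add atoms: none
Why: Proline-catalysed enamine aldol addition, in which the E-enamine of 4 attacks the non-enolisable, strongly electrophilic keto group of 7 on the face where the catalyst's carboxylic acid hydrogen-bonds the ketone oxygen, which should set the (R) centre of 8, after which NaBH4 reduces the epimerisable aldehyde in the same pot faster than it touches the esters (the descriptor becomes S only through the change in priorities).

Step 7
Reactants: 9 bis(prop-2-en-1-yl) 2-hydroxy-2-[(2S)-1-[4-(benzyloxy)-3,5-dimethoxyphenyl]-3-hydroxypropan-2-yl]propanedioate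
Product: 10 prop-2-en-1-yl (3R,4S)-4-{[4-(benzyloxy)-3,5-dimethoxyphenyl]methyl}-3-hydroxy-2-oxooxolane-3-carboxylate (allyl ester trans and hydroxyl cis to the C4 arylmethyl group)
Conditions: TsOH·H2O (10 mol%), toluene (0.5 M), 70 °C, sealed vessel so that the liberated allyl alcohol stays in solution
Reagents that add atoms: none
Why: Protonation of one allyl ester carbonyl lets the primary hydroxyl add to it, and the tetrahedral intermediate expels allyl alcohol to form the O1–C2 bond; the closest known reaction type is the acid-catalysed, diastereotopic-group-selective lactonisation of a substituted hydroxy malonate. The ring closes in the 5-exo-trig mode, the attacked carbonyl lying outside the new five-membered ring. C3 becomes a stereocentre here and is controlled by the existing C4 centre, because the remaining allyl ester, the larger of the two C3 substituents, should prefer the ring face opposite to the C4 arylmethyl group and leave the small hydroxyl cis to it. The selectivity needed is between the two diastereotopic ester groups, and it is secured by keeping the acyl transfer reversible (acid, retained allyl alcohol, warming), so that both lactones interconvert through 9 and the trans-ester isomer should accumulate, with the kinetic preference expected to point the same way. The tertiary hydroxyl cannot compete because it could only close a three-membered ring, and C4 has no acidic hydrogen, so its configuration is not at risk.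

Step 8
Reactants: 10 prop-2-en-1-yl (3R,4S)-4-{[4-(benzyloxy)-3,5-dimethoxyphenyl]methyl}-3-hydroxy-2-oxooxolane-3-carboxylate
Product: 11 (3R,4S)-4-{[4-(benzyloxy)-3,5-dimethoxyphenyl]methyl}-3-hydroxy-2-oxooxolane-3-carboxylic acid
Conditions: Pd(PPh3)4 (3 mol%), HCO2H, Et3N, THF, rt; brief cold acidic work-up
Reagents that add atoms: none
Why: Tsuji–Trost-type deallylation, in which zerovalent palladium ionises the allyl ester to a pi-allyl complex and the carboxylate and formate reduces the allyl fragment to propene, so that the acid is released under neutral conditions without opening the lactone, cleaving the benzyl ether or disturbing C3.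

Step 9
Reactants: 11 (3R,4S)-4-{[4-(benzyloxy)-3,5-dimethoxyphenyl]methyl}-3-hydroxy-2-oxooxolane-3-carboxylic acid
Product: 12 (3R,4S)-4-{[4-(benzyloxy)-3,5-dimethoxyphenyl]methyl}-3-hydroxy-3-(hydroxymethyl)oxolan-2-one
Conditions: BH3·SMe2 (2.5 equiv), THF, 0 °C to rt; MeOH quench
Reagents that add atoms: none
Why: Chemoselective borane reduction of a carboxylic acid through its acyloxyborane, which is much faster than reduction of the lactone and does not involve either stereocentre.

Step 10
Reactants: 12 (3R,4S)-4-{[4-(benzyloxy)-3,5-dimethoxyphenyl]methyl}-3-hydroxy-3-(hydroxymethyl)oxolan-2-one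
Product: 13 (3R,4S)-4-{[4-(benzyloxy)-3,5-dimethoxyphenyl]methyl}-3-hydroxy-2-oxooxolane-3-carbaldehyde
Conditions: (COCl)2, DMSO, CH2Cl2, −78 °C; Et3N, −78 to −30 °C; used crude at once
Reagents that add atoms: none
Why: Swern oxidation converts the primary alcohol into the aldehyde at low temperature, the tertiary hydroxyl cannot be oxidised, and an activated-DMSO oxidant is chosen because it does not cleave the 1,2-diol.

Step 11
Reactants: 14 4-bromo-2-methoxyphenol
Product: 15 1-(benzyloxy)-4-bromo-2-methoxybenzene
Conditions: BnBr (1.1 equiv), K2CO3, acetone, reflux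
Reagents that add atoms: benzyl bromide, BrCc1ccccc1
Why: Williamson ether synthesis, the phenoxide displacing bromide from benzyl bromide.

Step 12
Reactants: 13 (3R,4S)-4-{[4-(benzyloxy)-3,5-dimethoxyphenyl]methyl}-3-hydroxy-2-oxooxolane-3-carbaldehyde, 15 1-(benzyloxy)-4-bromo-2-methoxybenzene
Product: 17 (3R,4S)-3-{[4-(benzyloxy)-3-methoxyphenyl](hydroxy)methyl}-4-{[4-(benzyloxy)-3,5-dimethoxyphenyl]methyl}-3-hydroxyoxolan-2-one (both epimers at the new carbinol carbon), via aryl Grignard reagent 16 (not isolated)
Conditions: 15, Mg (I2 cat.), THF, 50 °C; then 16 (2.5 equiv) added to 13, THF, −78 °C; aq. NH4Cl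
Reagents that add atoms: none
Why: Grignard addition, in which magnesium inserts into the C–Br bond of 15, the first equivalent of 16 deprotonates the tertiary hydroxyl and the next adds to the aldehyde, which at −78 °C is far more electrophilic than the lactone, the new carbinol centre being formed without control because it is removed in the next step while C3 and C4 are unaffected.

Step 13
Reactants: 17 (3R,4S)-3-{[4-(benzyloxy)-3-methoxyphenyl](hydroxy)methyl}-4-{[4-(benzyloxy)-3,5-dimethoxyphenyl]methyl}-3-hydroxyoxolan-2-one
Product: 18 (3S,4S)-3-hydroxy-4-[(4-hydroxy-3,5-dimethoxyphenyl)methyl]-3-[(4-hydroxy-3-methoxyphenyl)methyl]oxolan-2-one (CNP0315014.1)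
Conditions: H2 (3 atm), 10% Pd/C, EtOAc–AcOH (4:1), rt
Reagents that add atoms: none
Why: Catalytic hydrogenolysis cleaves both benzyl ethers and then the benzylic C–OH bond, which is activated by the para-hydroxyl of the liberated guaiacyl ring, while the non-benzylic tertiary C3–OH, the lactone and both stereocentres remain (the C3 descriptor changes from R to S only through the priority rules).

Compound list
1 | sinapic acid, (E)-3-(4-hydroxy-3,5-dimethoxyphenyl)prop-2-enoic acid | COc1cc(/C=C/C(=O)O)cc(OC)c1O | starting material
2 | 3-(4-hydroxy-3,5-dimethoxyphenyl)propanoic acid | COc1cc(CCC(=O)O)cc(OC)c1O | intermediate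
3 | benzyl 3-[4-(benzyloxy)-3,5-dimethoxyphenyl]propanoate | COc1cc(CCC(=O)OCc2ccccc2)cc(OC)c1OCc1ccccc1 | intermediate
4 | 3-[4-(benzyloxy)-3,5-dimethoxyphenyl]propanal | COc1cc(CCC=O)cc(OC)c1OCc1ccccc1 | intermediate
5 | tartronic acid, 2-hydroxypropanedioic acid | OC(C(=O)O)C(=O)O | starting material
6 | bis(prop-2-en-1-yl) 2-hydroxypropanedioate | C=CCOC(=O)C(O)C(=O)OCC=C | intermediate
7 | bis(prop-2-en-1-yl) 2-oxopropanedioate | C=CCOC(=O)C(=O)C(=O)OCC=C | intermediate
8 | bis(prop-2-en-1-yl) 2-hydroxy-2-[(2R)-1-[4-(benzyloxy)-3,5-dimethoxyphenyl]-3-oxopropan-2-yl]propanedioate | C=CCOC(=O)C(O)(C(=O)OCC=C)[C@H](C=O)Cc1cc(OC)c(OCc2ccccc2)c(OC)c1 | intermediate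
9 | bis(prop-2-en-1-yl) 2-hydroxy-2-[(2S)-1-[4-(benzyloxy)-3,5-dimethoxyphenyl]-3-hydroxypropan-2-yl]propanedioate | C=CCOC(=O)C(O)(C(=O)OCC=C)[C@H](CO)Cc1cc(OC)c(OCc2ccccc2)c(OC)c1 | intermediate
10 | prop-2-en-1-yl (3R,4S)-4-{[4-(benzyloxy)-3,5-dimethoxyphenyl]methyl}-3-hydroxy-2-oxooxolane-3-carboxylate | C=CCOC(=O)[C@@]1(O)C(=O)OC[C@@H]1Cc1cc(OC)c(OCc2ccccc2)c(OC)c1 | intermediate
11 | (3R,4S)-4-{[4-(benzyloxy)-3,5-dimethoxyphenyl]methyl}-3-hydroxy-2-oxooxolane-3-carboxylic acid | OC(=O)[C@@]1(O)C(=O)OC[C@@H]1Cc1cc(OC)c(OCc2ccccc2)c(OC)c1 | intermediate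
12 | (3R,4S)-4-{[4-(benzyloxy)-3,5-dimethoxyphenyl]methyl}-3-hydroxy-3-(hydroxymethyl)oxolan-2-one | OC[C@@]1(O)C(=O)OC[C@@H]1Cc1cc(OC)c(OCc2ccccc2)c(OC)c1 | intermediate
13 | (3R,4S)-4-{[4-(benzyloxy)-3,5-dimethoxyphenyl]methyl}-3-hydroxy-2-oxooxolane-3-carbaldehyde | O=C[C@@]1(O)C(=O)OC[C@@H]1Cc1cc(OC)c(OCc2ccccc2)c(OC)c1 | intermediate
14 | 4-bromo-2-methoxyphenol | COc1cc(Br)ccc1O | starting material
15 | 1-(benzyloxy)-4-bromo-2-methoxybenzene | COc1cc(Br)ccc1OCc1ccccc1 | intermediate
16 | [4-(benzyloxy)-3-methoxyphenyl]magnesium bromide | COc1cc([Mg]Br)ccc1OCc1ccccc1 | intermediate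
17 | (3R,4S)-3-{[4-(benzyloxy)-3-methoxyphenyl](hydroxy)methyl}-4-{[4-(benzyloxy)-3,5-dimethoxyphenyl]methyl}-3-hydroxyoxolan-2-one, both epimers at the carbinol carbon | COc1cc(C(O)[C@@]2(O)C(=O)OC[C@@H]2Cc2cc(OC)c(OCc3ccccc3)c(OC)c2)ccc1OCc1ccccc1 | intermediate
18 | (3S,4S)-3-hydroxy-4-[(4-hydroxy-3,5-dimethoxyphenyl)methyl]-3-[(4-hydroxy-3-methoxyphenyl)methyl]oxolan-2-one | COc1cc(C[C@@]2(O)C(=O)OC[C@@H]2Cc2cc(OC)c(O)c(OC)c2)ccc1O | target

Total step count: 13.
Longest linear sequence: 10 steps (steps 1, 2, 3, 6, 7, 8, 9, 10, 12 and 13, from 1 to 18).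

Steps most likely to fail

Step 7. The ring closure may discriminate poorly between the two ester groups, or the ring opening that lets the two lactones equilibrate may be too slow, so that both C3 configurations are carried forward. The fallback sets out from 9 and makes the selection between free carboxyl groups under fast aqueous equilibrium. LiOH in THF–H2O at 0 °C would remove both allyl groups to give 2-hydroxy-2-[(2S)-1-[4-(benzyloxy)-3,5-dimethoxyphenyl]-3-hydroxypropan-2-yl]propanedioic acid F1. On acidification and gentle warming in dilute aqueous HCl–dioxane, F1 should close to the lactone acids, which interconvert freely through F1 under these conditions. The trans acid would be drained from the equilibrium by crystallisation, and the route is rejoined at 11, so step 8 is not needed.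

Step 10. The hydroxy aldehyde may be lost through hydration, loss of the formyl group by retro-Claisen cleavage or acyl migration, before or during the Grignard addition. The fallback sets out from 12 and avoids both the aldehyde and the benzylic hydroxyl. TsCl, Et3N and catalytic Bu2SnO in CH2Cl2 would sulfonylate only the primary hydroxyl to give [(3R,4S)-4-{[4-(benzyloxy)-3,5-dimethoxyphenyl]methyl}-3-hydroxy-2-oxooxolan-3-yl]methyl 4-methylbenzenesulfonate F2. DBU would then close the tertiary oxygen onto the CH2 carbon to give the spiro-epoxide (3R,7S)-7-{[4-(benzyloxy)-3,5-dimethoxyphenyl]methyl}-1,5-dioxaspiro[2.4]heptan-4-one F3, with no bond to C3 broken. Reagent 16 with catalytic CuI in THF at −30 °C should open F3 at its CH2 terminus to give (3S,4S)-3-{[4-(benzyloxy)-3-methoxyphenyl]methyl}-4-{[4-(benzyloxy)-3,5-dimethoxyphenyl]methyl}-3-hydroxyoxolan-2-one F4. H2 over Pd/C in EtOAc would remove the two benzyl groups, and the route is rejoined at 18.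

Step 13. Hydrogenolysis of the hindered benzylic C–O bond may stall, or acid may ionise it and trigger Friedel–Crafts ring closure onto the syringyl ring. The fallback sets out from 17 and activates the leaving group so that no acid is needed. Ac2O and pyridine at 0 °C would acetylate only the secondary benzylic hydroxyl to give [4-(benzyloxy)-3-methoxyphenyl][(3R,4S)-4-{[4-(benzyloxy)-3,5-dimethoxyphenyl]methyl}-3-hydroxy-2-oxooxolan-3-yl]methyl acetate F5. H2 over Pd/C in neutral EtOAc–EtOH should then cleave the benzylic acetate and both benzyl ethers, and the route is rejoined at 18.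

Further compounds
F1 | step 7 | 2-hydroxy-2-[(2S)-1-[4-(benzyloxy)-3,5-dimethoxyphenyl]-3-hydroxypropan-2-yl]propanedioic acid | OC(=O)C(O)(C(=O)O)[C@H](CO)Cc1cc(OC)c(OCc2ccccc2)c(OC)c1
F2 | step 10 | [(3R,4S)-4-{[4-(benzyloxy)-3,5-dimethoxyphenyl]methyl}-3-hydroxy-2-oxooxolan-3-yl]methyl 4-methylbenzenesulfonate | Cc1ccc(cc1)S(=O)(=O)OC[C@@]1(O)C(=O)OC[C@@H]1Cc1cc(OC)c(OCc2ccccc2)c(OC)c1
F3 | step 10 | (3R,7S)-7-{[4-(benzyloxy)-3,5-dimethoxyphenyl]methyl}-1,5-dioxaspiro[2.4]heptan-4-one | C1O[C@@]12C(=O)OC[C@@H]2Cc2cc(OC)c(OCc3ccccc3)c(OC)c2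
F4 | step 10 | (3S,4S)-3-{[4-(benzyloxy)-3-methoxyphenyl]methyl}-4-{[4-(benzyloxy)-3,5-dimethoxyphenyl]methyl}-3-hydroxyoxolan-2-one | COc1cc(C[C@@]2(O)C(=O)OC[C@@H]2Cc2cc(OC)c(OCc3ccccc3)c(OC)c2)ccc1OCc1ccccc1
F5 | step 13 | [4-(benzyloxy)-3-methoxyphenyl][(3R,4S)-4-{[4-(benzyloxy)-3,5-dimethoxyphenyl]methyl}-3-hydroxy-2-oxooxolan-3-yl]methyl acetate | COc1cc(C(OC(C)=O)[C@@]2(O)C(=O)OC[C@@H]2Cc2cc(OC)c(OCc3ccccc3)c(OC)c2)ccc1OCc1ccccc1
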